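**Plan**

- Retrosynthetic cuts, in order: the ketal bond C1–O2, then C1–O8 together with the side-chain bond C1'–C2' (the CH2 on C1 to the allylic CH2), then C5–C6 and C4–C5; in the side chain the C3'=C4' olefin and the C5'–benzyl bond.
- Enabling feature: C1 is a ketal carbon (ketone oxidation level) shared by the oxolane ring (O8) and the 1,3-dioxane ring (O2), and C1' is a plain CH2 next to an allylic CH2. C1/C1' can therefore be a terminal alkyne C≡C–H three atoms from the C5 tertiary hydroxyl, and the bond to be made is a vinyl–allyl bond.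
- Forward, core: D-tartrate acetonide, then enolate aldol with a glyoxylate (C4–C5), oxidation, and Grignard addition of the butynyl unit (C5–C6). Forward, side chain: Evans benzylation, Wittig olefination, reduction, carbonate formation.
- Ring order: the key step closes the oxolane ring (O8–C1) while joining the two fragments at C1'–C2'; the final acid step closes the 1,3-dioxane ring (O2–C1) and removes all protecting groups.
- Stereochemistry: C3 from D-tartaric acid; C4 from attack on the enolate face anti to the C3 ester; C5 from chelation-controlled Grignard addition; C1 dictated by the bridged bicycle; C5' from the oxazolidinone auxiliary; the (E)-olefin from a stabilised ylide, carried through the allyl-palladium step.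

Key step: step 12

Remark: atoms are numbered as in the target throughout (C1 ketal carbon, O2, C3, C4, C5, C6, C7, O8; side chain C1'–C6' counted from C1); the carbinol centre created in step 3 is formed as an epimer mixture and is removed in step 4.

**Step 1**
Reactants: 1 di-tert-butyl D-tartrate
Product: 2 di-tert-butyl (4S,5S)-2,2-dimethyl-1,3-dioxolane-4,5-dicarboxylate
Conditions: 2-methoxypropene, PPTS (cat.), CH2Cl2, 0 °C to rt
Reagents that add atoms: 2-methoxypropene COC(C)=C
Why: Acid-catalysed isopropylidenation of the trans diol under conditions mild enough for tert-butyl esters; no stereocentre is touched.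

**Step 2**
Reactants: 3 di-tert-butyl L-tartrate
Product: 4 tert-butyl glyoxylate
Conditions: H5IO6, Et2O, rt; distil
Reagents that add atoms: none
Why: Malaprade glycol cleavage of the vicinal diol should give two molecules of the aldehyde ester.

**Step 3**
Reactants: 2 di-tert-butyl (4S,5S)-2,2-dimethyl-1,3-dioxolane-4,5-dicarboxylate; 4 tert-butyl glyoxylate
Product: 6 di-tert-butyl (4R,5S)-4-(2-tert-butoxy-1-hydroxy-2-oxoethyl)-2,2-dimethyl-1,3-dioxolane-4,5-dicarboxylate (carbinol epimers), via lithium enolate 5 (not isolated)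
Conditions: LDA, THF/DMPU, −78 °C; then 4, −78 °C; AcOH quench at −78 °C
Reagents that add atoms: none
Why: Aldol addition of the tartrate acetonide ester enolate (Seebach-type α-functionalisation of tartrate); the aldehyde should add to the enolate face anti to the ester on the neighbouring ring carbon, which sets C4 with the two ring esters cis.

**Step 4**
Reactants: 6 aldol adduct
Product: 7 di-tert-butyl (4S,5S)-4-(2-tert-butoxy-2-oxoacetyl)-2,2-dimethyl-1,3-dioxolane-4,5-dicarboxylate
Conditions: Dess–Martin periodinane, CH2Cl2, rt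
Reagents that add atoms: none
Why: Dess–Martin oxidation of the secondary α-hydroxy ester converges both carbinol epimers on one non-enolisable α-keto ester.

**Step 5**
Reactants: 7 keto ester; 8 (4-bromobut-1-yn-1-yl)trimethylsilane
Product: 10 di-tert-butyl (4S,5S)-4-[(2R)-1-tert-butoxy-2-hydroxy-1-oxo-6-(trimethylsilyl)hex-5-yn-2-yl]-2,2-dimethyl-1,3-dioxolane-4,5-dicarboxylate, via Grignard reagent 9 (not isolated)
Conditions: 8, Mg, THF, rt; then added to 7 with MgBr2·OEt2, CH2Cl2, −78 °C; aqueous work-up
Reagents that add atoms: none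
Why: Chelation-controlled (Cram chelate) Grignard addition to the ketone of the α-keto ester; with magnesium bridging the ketone oxygen and the dioxolane oxygen on C4, the reagent should enter from the face flanked only by the C3–H, anti to the C4 tert-butyl ester, which gives the (R)-carbinol at C5.

**Step 6**
Reactants: 10 silylalkyne carbinol
Product: 11 di-tert-butyl (4S,5S)-4-[(2R)-1-tert-butoxy-2-hydroxy-1-oxohex-5-yn-2-yl]-2,2-dimethyl-1,3-dioxolane-4,5-dicarboxylate
Conditions: TBAF, AcOH, THF, 0 °C
Reagents that add atoms: none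
Why: Fluoride-induced protodesilylation of the alkynylsilane; the acetic acid buffer should suppress retro-aldol cleavage of the tertiary β-hydroxy ester.

**Step 7**
Reactants: 12 (R)-4-benzyl-3-propionyloxazolidin-2-one
Product: 14 (R)-4-benzyl-3-[(S)-2-methyl-3-phenylpropanoyl]oxazolidin-2-one, via sodium enolate 13 (not isolated)
Conditions: NaHMDS, THF, −78 °C; BnBr, −78 to −40 °C
Reagents that add atoms: benzyl bromide BrCc1ccccc1
Why: Evans asymmetric alkylation; the chelated (Z)-enolate is benzylated on the face opposite the C4 benzyl group of the auxiliary, which sets the (S) centre that becomes C5'.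

**Step 8**
Reactants: 14 alkylated imide
Product: 15 (S)-2-methyl-3-phenylpropan-1-ol
Conditions: LiBH4, H2O (1 equiv), Et2O, 0 °C
Reagents that add atoms: none
Why: Reductive cleavage of the N-acyl oxazolidinone to the primary alcohol, which should proceed without epimerisation and releases the auxiliary.

**Step 9**
Reactants: 15 (S)-2-methyl-3-phenylpropan-1-ol
Product: 17 ethyl (S,E)-2,4-dimethyl-5-phenylpent-2-enoate, via aldehyde 16 (not isolated)
Conditions: TPAP (cat.), NMO, 4 Å MS, CH2Cl2, rt; then Ph3P=C(CH3)CO2Et, rt to 40 °C, one pot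
Reagents that add atoms: ethyl 2-(triphenylphosphoranylidene)propanoate CCOC(=O)C(C)=P(c1ccccc1)(c1ccccc1)c1ccccc1
Why: Ley–Griffith oxidation followed in the same flask by Wittig olefination with a stabilised α-methyl ylide should give the (E)-trisubstituted enoate, and trapping the α-chiral aldehyde in situ guards against racemisation.

**Step 10**
Reactants: 17 enoate
Product: 18 (S,E)-2,4-dimethyl-5-phenylpent-2-en-1-ol
Conditions: DIBAL-H, CH2Cl2, −78 °C; Rochelle salt work-up
Reagents that add atoms: none
Why: 1,2-Reduction of the conjugated ester to the allylic alcohol with retention of olefin geometry.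

**Step 11**
Reactants: 18 allylic alcohol
Product: 19 tert-butyl [(S,E)-2,4-dimethyl-5-phenylpent-2-en-1-yl] carbonate
Conditions: Boc2O, DMAP (cat.), CH2Cl2, 0 °C to rt
Reagents that add atoms: di-tert-butyl dicarbonate CC(C)(C)OC(=O)OC(=O)OC(C)(C)C
Why: O-Acylation of the primary allylic alcohol gives the carbonate that serves as precursor of the allylpalladium complex and as internal source of base.

**Step 12**
Reactants: 11 alkynyl carbinol; 19 allyl carbonate
Product: 20 di-tert-butyl (4S,5S)-4-[(2R,5E)-2-(tert-butoxycarbonyl)-5-[(3E,5S)-3,5-dimethyl-6-phenylhex-3-en-1-ylidene]oxolan-2-yl]-2,2-dimethyl-1,3-dioxolane-4,5-dicarboxylate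
Conditions: Pd2(dba)3 (2.5 mol %), tri(2-furyl)phosphine (10 mol %), THF, 40 °C
Reagents that add atoms: none
Why: Proposed new method: oxidative addition of Pd(0) to carbonate 19 gives a cationic syn-(η3-allyl)palladium(II) complex with tert-butoxide as the only base (CO2 is lost); the complex binds the terminal alkyne of 11, the C5 hydroxyl adds anti to C1 in a 5-exo-dig oxypalladation that closes the oxolane ring, and C(sp2)–C(sp3) reductive elimination from the σ-vinyl(allyl)palladium forms the C1'–C2' bond between the former alkyne CH and the allyl CH2 and returns Pd(0). The closest known reaction types are the Pd(0)-catalysed cyclisation–coupling of 4-alkyn-1-ol alkoxides with aryl or vinyl halides to 2-alkylidene oxolanes and the Pd(0)-catalysed annulation–allylation of o-alkynylphenols, o-alkynylanilides and alkynoates with allyl esters; the combination of a tertiary aliphatic hydroxyl, an unactivated terminal alkyne and a trisubstituted allyl unit has not been shown, hence the label. No stereocentre is created: the (E)-geometry of the enol ether follows from anti addition and retentive reductive elimination but disappears in step 13, C5 is untouched, and the side-chain (E)-olefin and the C5' centre are carried through. Three selectivities are needed: C- over O-allylation (the hindered, ester-flanked tertiary hydroxyl is a poor partner for direct attack on the allyl ligand, whereas the fully substituted C5 favours ring closure); 5-exo over 6-endo (terminal alkyne, attack at the internal carbon); and linear (E) over branched or (Z) coupling (reductive elimination at the unsubstituted CH2 terminus of the kinetically formed syn-allyl complex before syn–anti exchange). Because one equivalent of tert-butoxide is released per turnover and is consumed by the O–H, the medium stays close to neutral, which should hold back retro-aldol cleavage at C4–C5 and epimerisation at C3.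

**Step 13**
Reactants: 20 enol ether
Product: 21 (1S,3S,4S,5R)-1-[(3E,5S)-3,5-dimethyl-6-phenylhex-3-en-1-yl]-4-hydroxy-2,8-dioxabicyclo[3.2.1]octane-3,4,5-tricarboxylic acid
Conditions: TFA/CH2Cl2/H2O (10:10:1), rt; evaporate
Reagents that add atoms: none
Why: Acidolysis removes the acetonide and the three tert-butyl esters, protonation of the enol ether at C1' gives the C1 oxocarbenium ion, and reversible acid-catalysed ketalisation should funnel to the 2,8-dioxabicyclo[3.2.1]octane in which the C3 oxygen closes the 1,3-dioxane ring; the configuration at C1 is fixed by the bridged bicycle once O8 and O2 are both bonded to it.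

**Compound list**

1 | di-tert-butyl D-tartrate, di-tert-butyl (2S,3S)-2,3-dihydroxybutanedioate | CC(C)(C)OC(=O)[C@@H](O)[C@H](O)C(=O)OC(C)(C)C | starting material
2 | di-tert-butyl (4S,5S)-2,2-dimethyl-1,3-dioxolane-4,5-dicarboxylate | CC(C)(C)OC(=O)[C@H]1OC(C)(C)O[C@@H]1C(=O)OC(C)(C)C | intermediate
3 | di-tert-butyl L-tartrate, di-tert-butyl (2R,3R)-2,3-dihydroxybutanedioate | CC(C)(C)OC(=O)[C@H](O)[C@@H](O)C(=O)OC(C)(C)C | starting material
4 | tert-butyl glyoxylate (tert-butyl 2-oxoacetate) | O=CC(=O)OC(C)(C)C | intermediate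
5 | lithium ester enolate of 2 | CC(C)(C)OC(O[Li])=C1OC(C)(C)O[C@@H]1C(=O)OC(C)(C)C | intermediate
6 | di-tert-butyl (4R,5S)-4-(2-tert-butoxy-1-hydroxy-2-oxoethyl)-2,2-dimethyl-1,3-dioxolane-4,5-dicarboxylate, carbinol epimers, ring esters cis | CC(C)(C)OC(=O)C(O)[C@]1(OC(C)(C)O[C@@H]1C(=O)OC(C)(C)C)C(=O)OC(C)(C)C | intermediate
7 | di-tert-butyl (4S,5S)-4-(2-tert-butoxy-2-oxoacetyl)-2,2-dimethyl-1,3-dioxolane-4,5-dicarboxylate | CC(C)(C)OC(=O)C(=O)[C@]1(OC(C)(C)O[C@@H]1C(=O)OC(C)(C)C)C(=O)OC(C)(C)C | intermediate
8 | (4-bromobut-1-yn-1-yl)trimethylsilane | C[Si](C)(C)C#CCCBr | starting material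
9 | [4-(trimethylsilyl)but-3-yn-1-yl]magnesium bromide | C[Si](C)(C)C#CCC[Mg]Br | intermediate
10 | di-tert-butyl (4S,5S)-4-[(2R)-1-tert-butoxy-2-hydroxy-1-oxo-6-(trimethylsilyl)hex-5-yn-2-yl]-2,2-dimethyl-1,3-dioxolane-4,5-dicarboxylate | C[Si](C)(C)C#CCC[C@](O)(C(=O)OC(C)(C)C)[C@]1(OC(C)(C)O[C@@H]1C(=O)OC(C)(C)C)C(=O)OC(C)(C)C | intermediate
11 | di-tert-butyl (4S,5S)-4-[(2R)-1-tert-butoxy-2-hydroxy-1-oxohex-5-yn-2-yl]-2,2-dimethyl-1,3-dioxolane-4,5-dicarboxylate | C#CCC[C@](O)(C(=O)OC(C)(C)C)[C@]1(OC(C)(C)O[C@@H]1C(=O)OC(C)(C)C)C(=O)OC(C)(C)C | intermediate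
12 | (R)-4-benzyl-3-propionyloxazolidin-2-one | CCC(=O)N1[C@H](Cc2ccccc2)COC1=O | starting material
13 | sodium (Z)-enolate of 12 | C/C=C(\O[Na])N1[C@H](Cc2ccccc2)COC1=O | intermediate
14 | (R)-4-benzyl-3-[(S)-2-methyl-3-phenylpropanoyl]oxazolidin-2-one | C[C@@H](Cc1ccccc1)C(=O)N1[C@H](Cc2ccccc2)COC1=O | intermediate
15 | (S)-2-methyl-3-phenylpropan-1-ol | C[C@@H](Cc1ccccc1)CO | intermediate
16 | (S)-2-methyl-3-phenylpropanal | C[C@@H](Cc1ccccc1)C=O | intermediate
17 | ethyl (S,E)-2,4-dimethyl-5-phenylpent-2-enoate | CCOC(=O)/C(C)=C/[C@@H](C)Cc1ccccc1 | intermediate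
18 | (S,E)-2,4-dimethyl-5-phenylpent-2-en-1-ol | OC/C(C)=C/[C@@H](C)Cc1ccccc1 | intermediate
19 | tert-butyl [(S,E)-2,4-dimethyl-5-phenylpent-2-en-1-yl] carbonate | CC(C)(C)OC(=O)OC/C(C)=C/[C@@H](C)Cc1ccccc1 | intermediate
20 | di-tert-butyl (4S,5S)-4-[(2R,5E)-2-(tert-butoxycarbonyl)-5-[(3E,5S)-3,5-dimethyl-6-phenylhex-3-en-1-ylidene]oxolan-2-yl]-2,2-dimethyl-1,3-dioxolane-4,5-dicarboxylate | C/C(=C\[C@@H](C)Cc1ccccc1)C/C=C1\CC[C@@](C(=O)OC(C)(C)C)(O1)[C@]2(OC(C)(C)O[C@@H]2C(=O)OC(C)(C)C)C(=O)OC(C)(C)C | intermediate
21 | (1S,3S,4S,5R)-1-[(3E,5S)-3,5-dimethyl-6-phenylhex-3-en-1-yl]-4-hydroxy-2,8-dioxabicyclo[3.2.1]octane-3,4,5-tricarboxylic acid | C/C(=C\[C@@H](C)Cc1ccccc1)CC[C@@]12CC[C@@](C(=O)O)(O1)[C@](O)(C(=O)O)[C@@H](C(=O)O)O2 | target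

**Totals**

Total step count: 13. Longest linear sequence: 7 steps (steps 1, 3, 4, 5, 6, 12, 13 from 1; equally steps 7–13 from 12).

**Steps most likely to fail**

1. Step 12 (proposed new method). What may go wrong: direct O-allylation of the hydroxyl by the allylpalladium complex, or retro-aldol cleavage at C4–C5 under the transient alkoxide, may outrun oxypalladation; syn–anti exchange of the allyl ligand may erode the (E)-geometry; coupling may occur at the substituted allyl terminus. Fallback with known chemistry, setting out from 18 and 11 and returning at 21: alcohol 18 is converted with CBr4/PPh3 (CH2Cl2, 0 °C) into (S,E)-1-bromo-2,4-dimethyl-5-phenylpent-2-ene F1. The copper acetylide of 11 (CuI, NaI, K2CO3, DMF, rt) is then alkylated by F1 in an SN2 sense, which forms the same C1'–C2' bond with retention of the (E)-olefin and should give the skipped enyne F2. Cationic gold(I) (Ph3PAuCl/AgOTf cat., CH2Cl2, rt) should effect 5-exo-dig hydroalkoxylation by the C5 hydroxyl to the (Z)-enol ether F3, the geometrical isomer of 20. Under the conditions of step 13, F3 converges on 21.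

2. Step 5. What may go wrong: addition through a non-chelated transition state may deliver the alkyl group to the opposite face of the keto ester, or β-hydride transfer from the Grignard reagent may reduce the ketone. Fallback, setting out from 2 and returning at 11, in which the resident and incoming groups at C5 are exchanged so that the opposite facial preference gives the required configuration: the enolate 5 of 2 is added to commercial pent-4-ynal to give the hydroxy ester F4, and Dess–Martin oxidation gives the ketone F5. Vinylmagnesium bromide (MgBr2·OEt2, CH2Cl2, −78 °C) gives the tertiary vinyl carbinol F6, in which vinyl stands for the future carboxyl. Ozonolysis of the vinyl group (O3, CH2Cl2/MeOH, −78 °C, indicator-controlled; Me2S) gives the α-hydroxy aldehyde F7, Pinnick oxidation gives the acid F8, and esterification with tert-butyl 2,2,2-trichloroacetimidate (BF3·OEt2 cat.) gives 11.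

3. Step 3. What may go wrong: ring-opening β-elimination of the lithium enolate before C–C bond formation, and loss of facial selectivity at C4 in the closed lithium aldol transition state. Fallback, setting out from 2 and returning at 6: the enolate is trapped as it forms (LDA in the presence of TMSCl, THF, −78 °C) as the silyl ketene acetal F9. F9 is then combined with 4 in a Lewis-acid-mediated Mukaiyama aldol addition (TiCl3(OiPr), CH2Cl2, −78 °C) through an open transition state, again anti to the neighbouring ester, to give 6.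

**Further compounds**

F1 | step 12 | (S,E)-1-bromo-2,4-dimethyl-5-phenylpent-2-ene | BrC/C(C)=C/[C@@H](C)Cc1ccccc1
F2 | step 12 | di-tert-butyl (4S,5S)-4-[(2R,8E,10S)-1-tert-butoxy-2-hydroxy-8,10-dimethyl-1-oxo-11-phenylundec-8-en-5-yn-2-yl]-2,2-dimethyl-1,3-dioxolane-4,5-dicarboxylate | C/C(=C\[C@@H](C)Cc1ccccc1)CC#CCC[C@](O)(C(=O)OC(C)(C)C)[C@]1(OC(C)(C)O[C@@H]1C(=O)OC(C)(C)C)C(=O)OC(C)(C)C
F3 | step 12 | (5Z)-isomer of 20, di-tert-butyl (4S,5S)-4-[(2R,5Z)-2-(tert-butoxycarbonyl)-5-[(3E,5S)-3,5-dimethyl-6-phenylhex-3-en-1-ylidene]oxolan-2-yl]-2,2-dimethyl-1,3-dioxolane-4,5-dicarboxylate | C/C(=C\[C@@H](C)Cc1ccccc1)C/C=C1/CC[C@@](C(=O)OC(C)(C)C)(O1)[C@]2(OC(C)(C)O[C@@H]2C(=O)OC(C)(C)C)C(=O)OC(C)(C)C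
F4 | step 5 | di-tert-butyl (4R,5S)-4-(1-hydroxypent-4-yn-1-yl)-2,2-dimethyl-1,3-dioxolane-4,5-dicarboxylate, carbinol epimers | C#CCCC(O)[C@]1(OC(C)(C)O[C@@H]1C(=O)OC(C)(C)C)C(=O)OC(C)(C)C
F5 | step 5 | di-tert-butyl (4S,5S)-2,2-dimethyl-4-(pent-4-ynoyl)-1,3-dioxolane-4,5-dicarboxylate | C#CCCC(=O)[C@]1(OC(C)(C)O[C@@H]1C(=O)OC(C)(C)C)C(=O)OC(C)(C)C
F6 | step 5 | di-tert-butyl (4S,5S)-4-[(3S)-3-hydroxyhept-1-en-6-yn-3-yl]-2,2-dimethyl-1,3-dioxolane-4,5-dicarboxylate | C#CCC[C@](O)(C=C)[C@]1(OC(C)(C)O[C@@H]1C(=O)OC(C)(C)C)C(=O)OC(C)(C)C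
F7 | step 5 | di-tert-butyl (4S,5S)-4-[(2R)-2-hydroxy-1-oxohex-5-yn-2-yl]-2,2-dimethyl-1,3-dioxolane-4,5-dicarboxylate | C#CCC[C@](O)(C=O)[C@]1(OC(C)(C)O[C@@H]1C(=O)OC(C)(C)C)C(=O)OC(C)(C)C
F8 | step 5 | (2R)-2-[(4S,5S)-4,5-bis(tert-butoxycarbonyl)-2,2-dimethyl-1,3-dioxolan-4-yl]-2-hydroxyhex-5-ynoic acid | C#CCC[C@](O)(C(=O)O)[C@]1(OC(C)(C)O[C@@H]1C(=O)OC(C)(C)C)C(=O)OC(C)(C)C
F9 | step 3 | tert-butyl (4S)-5-[tert-butoxy(trimethylsilyloxy)methylidene]-2,2-dimethyl-1,3-dioxolane-4-carboxylate | CC(C)(C)OC(O[Si](C)(C)C)=C1OC(C)(C)O[C@@H]1C(=O)OC(C)(C)C
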